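## The problem

The target, (2S)-7-hydroxy-2-(4-hydroxyphenyl)-6,8-bis(3-methylbut-2-en-1-yl)chroman-4-one (15), is a flavanone. Benzo ring A is fused to the dihydropyranone ring C through C4a and C8a, and ring B, a 4-hydroxyphenyl group, sits on C2. The only stereocenter is C2 (S). It is a benzylic ether carbon beta to the C4 ketone, so it has nothing to relay its configuration to and nothing in the molecule can set it; an external chiral agent must. Once set, it is threatened by base (retro-oxa-Michael opening to the 2'-hydroxychalcone) and by strong acid (ionisation of the C2–O1 bond, helped by the para oxygen of ring B). Ring A is substituted everywhere except C5: oxygen at C7 and C8a, prenyl groups at C6 and C8, the acyl carbon C4 at C4a. Direct prenylation of a resorcinol nucleus gives mixtures of C- and O-alkylation and of positional isomers, so ring A is the real construction problem. The two prenyl groups exclude hydrogenolysis, electrophilic halogenation, quinone oxidants and strong acids, because an ortho-prenyl phenol closes to a 2,2-dimethylchroman. The phenols must therefore be masked lightly and released gently. The enabling feature is that C7 with its two prenyl-bearing neighbours C6 and C8 is mirror-symmetric about C7 and is a dialkyl ketone in disguise (3). The remaining atoms, C5 as a CH and C4a carrying the two carboxyl-level carbons C8a and C4, are the skeleton of an alkoxymethylenemalonate (4). The oxidation levels of 3 and 4 add up to a resorcylate with no oxidant, and C4 arrives as an ester.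

## Retrosynthesis

**15 from 14.** The two phenolic O–H bonds are traced back to methoxymethyl ethers in 14. One common group on both oxygens allows a single release step. An acetal is chosen over benzyl (hydrogenolysis would reduce the prenyl groups), over allyl (a terminal alkene would interfere in the palladium step) and over esters (their basic cleavage opens ring C). The forward step must cleave two aryl acetals without touching C2 or the prenyl groups.

**14 from 12 and 13.** The C2–aryl bond is cut, which removes the stereocenter and leaves the flat chromone 12 and the boronic acid 13. The neighbouring cut at O1–C2 would lead to an open-chain hydroxy enone whose enantioselective oxa-Michael closure is poorly controlled for unactivated substrates. A cut at C2–C3 would need an aldol of defined configuration and then an inverting etherification. The aryl–C2 cut asks a chiral catalyst to choose one face of an achiral, rigid enone, and it attaches ring B in the same step. The forward reaction needs face selectivity on an electron-rich chromone, no aromatisation to the flavone, and indifference to two trisubstituted alkenes.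

**12 from 10.** O1–C2 and C2–C3 are cut, so that C2 becomes a one-carbon unit delivered by an amide acetal to the methyl ketone 10. The enaminone 11 is the intermediate. The alternative through an alkynyl ketone would need a more elaborate acyl donor and an acetylide. The forward reaction is a condensation followed by a mild acid-mediated ring closure.

**10 from 8 and 8 from 7.** The C3–C4 bond is cut, so the acetyl group becomes the ethyl ester of 8, and the MOM ether is taken off to reveal the resorcylate 7. Carrying an acetyl group through the ring construction was rejected. An acetyl-bearing methylene partner would close ring A by aldol condensation on the ketone, not by Claisen condensation on the ester, and would give the wrong arene. Only the 4-OH of 7 needs protection, because the 2-OH is tied up by the ester carbonyl.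

**7 from 3 and 4.** Ring A is cut at C5–C6 and C8–C8a. This leaves the symmetric ketone 3 as the C6–C7–C8 unit and diethyl ethoxymethylidenemalonate 4 as C5, C4a, C8a and C4. The cut is preferred to any functionalisation of an existing arene because it places both prenyl groups, both oxygens and the acyl carbon in one operation with no positional choice. It turns a pentasubstituted benzene into two acyclic compounds with no stereochemistry. The forward reaction must achieve one addition-elimination and one carbon-acylation. The open-chain adduct 5 and its O-acylated form, the 2-pyranone 6, are expected on the way.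

**3 from 1 and 2.** One alpha C–C bond of 3 is cut, giving 6-methylhept-5-en-2-one 1 and prenyl bromide 2. The ketone 1 already carries one of the two side chains, so a single alkylation at its methyl group suffices.

## Roads not taken

**Alternative 1:** The cut is made in the side chains. Both trisubstituted C=C bonds are formed last by twofold cross-metathesis of the (S)-6,8-diallylflavanone A2 with 2-methylbut-2-ene A3 under the second-generation Grubbs catalyst RuCl2(H2IMes)(PCy3)(=CHPh), giving the monosilylated flavanone A1.
- Merits: allyl-to-prenyl cross-metathesis is dependable, and the diallyl arene can be reached with defined regiochemistry by two rounds of O-allylation and aromatic Claisen rearrangement on a commercial resorcinol ketone.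
- Weak points: two rearrangement cycles lengthen the route to roughly ten steps. The terminal alkenes must either pass through the asymmetric ring-C chemistry or be made after it. The free C7 hydroxyl between two allyl groups invites ruthenium hydride isomerisation to propenyl groups on the chiral material.
- Comparison: in precedent this road is better than the chosen one, since every step is established. The chosen plan sets against that a shorter sequence, prenyl groups present from step 1 that never have to be made on a chiral phenol-bearing flavanone, and a single unproven step placed early on inexpensive material.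

**Alternative 2:** The cut is O1–C8a. The anti-1,3-diol A5, which carries an aryl bromide at the future C8a, is closed by intramolecular O-arylation with CuI (monovalent copper), a phenanthroline-type ligand and Cs2CO3 to the flavan-4-ol A4. Oxidation at C4 and deprotection follow.
- Merits: C2 is set as a carbinol by reliable asymmetric carbonyl chemistry and is not exposed to ring-opening conditions until the end. Here it is stronger than the chosen plan, which relies on catalyst control at an electron-rich chromone.
- Weak points: the bromide of A5 is flanked by a prenyl group and the carbinol chain, a poor setting for copper etherification with a secondary alcohol. A second stereocenter at C4 is built only to be oxidised away. The fully substituted ring A, with bromine added, still has to be assembled, so the main problem is postponed.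
- Comparison: the chosen plan is much shorter and solves ring A outright.

**Alternative 3:** Ring A is cut into a vinylketene and an alkyne. Irradiation of the dienyl diazoketone A7 with the siloxyalkyne A8 starts a Wolff rearrangement, a [2+2] cycloaddition, a four-electron ring opening and a six-electron closure, and gives the resorcinol monosilyl ether A6.
- Merits: the benzannulation is regiospecific, neutral and known as a reaction class. It also differentiates the two oxygens of ring A automatically. In precedent for the ring-forming event it is ahead of the chosen plan.
- Weak points: both partners need several steps (diazo transfer on a skipped diene that can conjugate; ynolate chemistry for A8). Photolysis of a diazo compound beside electron-rich alkenes risks cyclopropanation. A6 lacks the C4 carbon, so an acylation at C4a of an acid-sensitive prenylated phenol would still be required.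
- Comparison: the chosen plan delivers C4 as an ester in the ring-forming step, from two bulk chemicals, and chelation differentiates the two oxygens.

Key step: step 2

Assumption on the chemistry: the (R)-configured pyridine-oxazoline ligand is taken to deliver the aryl group to the chromone face that gives the 2S product, by analogy with the sense of induction of the (S)-ligand on carbocyclic enones. If the sense proves opposite, the antipodal ligand is used with no other change. Boronic acid 13 and both ligand enantiomers are treated as purchasable.

## Route

Step 1
Reactants: 1 6-methylhept-5-en-2-one; 2 1-bromo-3-methylbut-2-ene (prenyl bromide)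
Product: 3 2,10-dimethylundeca-2,9-dien-6-one
Conditions: LiN(iPr)2 (1.05 equiv), THF, −78 °C; then 2 (1.1 equiv), DMPU, −78 → −20 °C
Reagents that add atoms: none
Why: Kinetic deprotonation by the hindered amide at −78 °C takes a proton from the methyl group of 1, and the terminal lithium enolate is alkylated at the primary carbon of the allylic bromide (enolate alkylation, SN2). The product is symmetric, so no regio- or stereochemical element is carried forward.

Step 2
Reactants: 3 2,10-dimethylundeca-2,9-dien-6-one; 4 diethyl 2-(ethoxymethylidene)propanedioate
Product: 7 ethyl 2,4-dihydroxy-3,5-bis(3-methylbut-2-en-1-yl)benzoate, via alkylidenemalonate adduct 5 (not isolated), via 2-pyranone reservoir 6 (not isolated)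
Conditions: LiN(iPr)2 (1.05 equiv), THF, −78 °C; 4 (0.95 equiv), −78 → 0 °C; then NaOEt (3.5 equiv), EtOH, 70 °C; cold 1 M HCl
Reagents that add atoms: none
Why: Proposed new method: the lithium enolate of 3 adds to the beta carbon of 4 and expels ethoxide (addition-elimination, forming C5–C6) to give 5, which the liberated ethoxide converts into its delocalised C6 anion; this first half is the known route from ketone enolates and alkoxymethylenemalonates to 3-carbalkoxy-2-pyranones, so partial O-acylation to 6 is expected. Under NaOEt in hot ethanol 6 is reopened at the lactone carbonyl, and the small equilibrium share of the C8 enolate of 5 attacks the ester that lies cis to the ketone chain (Claisen condensation of the Dieckmann type, forming C8–C8a) with loss of ethoxide. Ring A closes in the 6-exo-trig mode, the attacked carbonyl lying outside the new ring. The first-formed diketo tautomer of 7 is already at the oxidation level of a resorcinol and tautomerises to 7 without an oxidant, and the chelated phenoxide of 7 is the thermodynamic sink. The closest known reaction types are [3+3] Michael-Claisen benzannulations of acetonedicarboxylate-type 1,3-dinucleophiles with alkoxymethylene or alkynyl carbonyl partners, and carbanion- or alkoxide-induced ring transformations of 2-pyranones into arenes; what is new is an unactivated dialkyl ketone as the three-carbon partner. No stereocenter is formed. The selectivity needed is carbon over oxygen acylation in the closure, secured by reversible alkoxide conditions under which O-acylation is not a dead end; regiochemistry needs no control because 3 is symmetric, and a cis ester is guaranteed because C4a carries two ester groups.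

Step 3
Reactants: 7 ethyl 2,4-dihydroxy-3,5-bis(3-methylbut-2-en-1-yl)benzoate
Product: 8 ethyl 2-hydroxy-4-(methoxymethoxy)-3,5-bis(3-methylbut-2-en-1-yl)benzoate
Conditions: MOMCl (1.2 equiv), K2CO3 (2 equiv), acetone, 0 °C → rt
Reagents that add atoms: chloromethyl methyl ether, COCCl
Why: Williamson-type O-alkylation. The 2-OH is hydrogen-bonded to the ester carbonyl and is the weaker acid, so carbonate ionises and alkylates only the 4-OH (the future C7 oxygen) with the small, reactive chloride, despite the two ortho prenyl groups; this selectivity is standard for 2,4-dihydroxyaryl carbonyl compounds.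

Step 4
Reactants: 8 ethyl 2-hydroxy-4-(methoxymethoxy)-3,5-bis(3-methylbut-2-en-1-yl)benzoate
Product: 10 1-[2-hydroxy-4-(methoxymethoxy)-3,5-bis(3-methylbut-2-en-1-yl)phenyl]ethan-1-one, via alpha-silyl ketone 9 (not isolated)
Conditions: Me3SiCH2Li (4 equiv), THF/pentane, 0 °C → rt; then MeOH, rt; aq. NH4Cl
Reagents that add atoms: (trimethylsilyl)methyllithium, [Li]C[Si](C)(C)C
Why: Conversion of an ester into a methyl ketone with (trimethylsilyl)methyllithium. After one equivalent has formed the phenoxide, addition to the ester and loss of ethoxide give the alpha-silyl ketone 9, which is deprotonated at once to an enolate that resists a second addition. Methanol then cleaves the C–Si bond and leaves the methyl group that becomes C3.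

Step 5
Reactants: 10 1-[2-hydroxy-4-(methoxymethoxy)-3,5-bis(3-methylbut-2-en-1-yl)phenyl]ethan-1-one
Product: 12 7-(methoxymethoxy)-6,8-bis(3-methylbut-2-en-1-yl)-4H-chromen-4-one, via enaminone 11 (not isolated)
Conditions: Me2NCH(OMe)2 (3 equiv), PhMe, 95 °C; evaporate; AcOH, 60 °C
Reagents that add atoms: N,N-dimethylformamide dimethyl acetal, COC(OC)N(C)C
Why: Condensation of the methyl ketone with the amide acetal gives enaminone 11. In warm acetic acid the 2-OH adds to the beta carbon (6-endo-trig conjugate addition) and dimethylamine is lost, which is the enaminone route to chromones. The weak acid should leave the MOM ether and the prenyl groups untouched.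

Step 6
Reactants: 12 7-(methoxymethoxy)-6,8-bis(3-methylbut-2-en-1-yl)-4H-chromen-4-one; 13 [4-(methoxymethoxy)phenyl]boronic acid
Product: 14 (2S)-7-(methoxymethoxy)-2-[4-(methoxymethoxy)phenyl]-6,8-bis(3-methylbut-2-en-1-yl)-2,3-dihydro-4H-chromen-4-one
Conditions: 13 (2 equiv), Pd(OCOCF3)2 (10 mol%), (R)-4-tert-butyl-2-(pyridin-2-yl)-4,5-dihydrooxazole (12 mol%), NH4PF6 (30 mol%), H2O (5 equiv), ClCH2CH2Cl, 60 °C
Reagents that add atoms: none
Why: Enantioselective conjugate addition of an arylboronic acid to a chromone under a cationic divalent palladium/pyridine-oxazoline catalyst: transmetalation gives an aryl-palladium species, the C2=C3 bond inserts with the tert-butyl group of the ligand blocking one face, and water protonates the palladium enolate. C2 is set here by the catalyst alone, and the (R)-ligand is chosen to give 2S. The MOM ether keeps the ortho-prenyl phenol from oxidative cyclisation at palladium, and trisubstituted alkenes are poor partners for aryl-palladium insertion.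

Step 7
Reactants: 14 (2S)-7-(methoxymethoxy)-2-[4-(methoxymethoxy)phenyl]-6,8-bis(3-methylbut-2-en-1-yl)-2,3-dihydro-4H-chromen-4-one
Product: 15 (2S)-7-hydroxy-2-(4-hydroxyphenyl)-6,8-bis(3-methylbut-2-en-1-yl)-2,3-dihydro-4H-chromen-4-one
Conditions: 3 M aq. HCl, MeOH, 25 → 40 °C
Reagents that add atoms: none
Why: Acid-catalysed transacetalisation of both aryl MOM ethers to methanol (acetal cleavage), as routinely used on prenylated flavonoids. Dilute acid near room temperature is chosen so that the freed 7-OH does not add across a neighbouring prenyl group and ring C does not open and reclose.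

## Compound list

1 | 6-methylhept-5-en-2-one | CC(C)=CCCC(C)=O | starting material
2 | 1-bromo-3-methylbut-2-ene (prenyl bromide) | CC(C)=CCBr | starting material
3 | 2,10-dimethylundeca-2,9-dien-6-one | CC(C)=CCCC(=O)CCC=C(C)C | intermediate
4 | diethyl 2-(ethoxymethylidene)propanedioate | CCOC=C(C(=O)OCC)C(=O)OCC | starting material
5 | diethyl 2-[7-methyl-2-(3-methylbut-2-en-1-yl)-3-oxooct-6-en-1-ylidene]propanedioate (racemic; present as its enolate) | CCOC(=O)C(C(=O)OCC)=CC(CC=C(C)C)C(=O)CCC=C(C)C | intermediate (not isolated)
6 | ethyl 6-(4-methylpent-3-en-1-yl)-5-(3-methylbut-2-en-1-yl)-2-oxo-2H-pyran-3-carboxylate | CCOC(=O)C1=CC(CC=C(C)C)=C(CCC=C(C)C)OC1=O | intermediate (not isolated)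
7 | ethyl 2,4-dihydroxy-3,5-bis(3-methylbut-2-en-1-yl)benzoate | CCOC(=O)c1cc(CC=C(C)C)c(O)c(CC=C(C)C)c1O | intermediate
8 | ethyl 2-hydroxy-4-(methoxymethoxy)-3,5-bis(3-methylbut-2-en-1-yl)benzoate | CCOC(=O)c1cc(CC=C(C)C)c(OCOC)c(CC=C(C)C)c1O | intermediate
9 | 1-[2-hydroxy-4-(methoxymethoxy)-3,5-bis(3-methylbut-2-en-1-yl)phenyl]-2-(trimethylsilyl)ethan-1-one | C[Si](C)(C)CC(=O)c1cc(CC=C(C)C)c(OCOC)c(CC=C(C)C)c1O | intermediate (not isolated)
10 | 1-[2-hydroxy-4-(methoxymethoxy)-3,5-bis(3-methylbut-2-en-1-yl)phenyl]ethan-1-one | CC(=O)c1cc(CC=C(C)C)c(OCOC)c(CC=C(C)C)c1O | intermediate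
11 | (2E)-3-(dimethylamino)-1-[2-hydroxy-4-(methoxymethoxy)-3,5-bis(3-methylbut-2-en-1-yl)phenyl]prop-2-en-1-one | CN(C)/C=C/C(=O)c1cc(CC=C(C)C)c(OCOC)c(CC=C(C)C)c1O | intermediate (not isolated)
12 | 7-(methoxymethoxy)-6,8-bis(3-methylbut-2-en-1-yl)-4H-chromen-4-one | O=c1ccoc2c(CC=C(C)C)c(OCOC)c(CC=C(C)C)cc12 | intermediate
13 | [4-(methoxymethoxy)phenyl]boronic acid | COCOc1ccc(B(O)O)cc1 | starting material
14 | (2S)-7-(methoxymethoxy)-2-[4-(methoxymethoxy)phenyl]-6,8-bis(3-methylbut-2-en-1-yl)-2,3-dihydro-4H-chromen-4-one | CC(C)=CCc1cc2c(c(CC=C(C)C)c1OCOC)O[C@H](c1ccc(OCOC)cc1)CC2=O | intermediate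
15 | (2S)-7-hydroxy-2-(4-hydroxyphenyl)-6,8-bis(3-methylbut-2-en-1-yl)-2,3-dihydro-4H-chromen-4-one | CC(C)=CCc1cc2c(c(CC=C(C)C)c1O)O[C@H](c1ccc(O)cc1)CC2=O | target

## Step count and least certain steps

Total step count: 7. Longest linear sequence: 7 steps (1 to 15); 2, 4 and 13 are purchased.

**Step 2 (key step, proposed new method).**
- What may go wrong: the closure may stop at oxygen acylation, with ethoxide failing to return 6 to the open chain. The stabilised C6 anion of 5 may never be deprotonated at C8 under alkoxide. A second molecule of 4 may add at C6 and block aromatisation. A first adjustment inside the approach would be two further equivalents of amide base to form the C6,C8 dianion before warming.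
- Fallback (known chemistry): it sets out from prenyl bromide 2 and returns at 10. Purchased 1-(2,4-dihydroxyphenyl)ethan-1-one F1 is C-prenylated twice with 2 in aqueous KOH at 0 °C to room temperature. This nuclear alkylation of the resorcinolate is known but unselective, so 1-[2,4-dihydroxy-3,5-bis(3-methylbut-2-en-1-yl)phenyl]ethan-1-one F2 must be separated from mono- and O-prenylated material. F2 is then protected at its non-chelated hydroxyl with MOMCl and K2CO3 in acetone to give 10. Steps 2 to 4 are then not needed.

**Step 1.**
- What may go wrong: regiochemical leakage. Some deprotonation at the internal methylene, or proton transfer between product and enolate during the alkylation, would give branched and dialkylated ketones that are hard to remove and would spoil the symmetry on which step 2 relies.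
- Fallback: it sets out from 1 and returns at 3. Ketone 1 is condensed with N,N-dimethylhydrazine to 6-methylhept-5-en-2-one N,N-dimethylhydrazone F3. The azaenolate (n-BuLi, THF, 0 °C), which forms at the methyl group, is alkylated with 2 to 2,10-dimethylundeca-2,9-dien-6-one N,N-dimethylhydrazone F4. Hydrolysis with aqueous oxalic acid in a two-phase mixture gives 3.

**Step 4.**
- What may go wrong: sluggish addition to an ester deactivated by the ortho phenoxide, or loss of the mono-addition stop so that some tertiary alcohol forms.
- Fallback: it sets out from 8 and returns at 10. Ester 8 is converted with MeNH(OMe)·HCl and iPrMgCl (THF, −20 → 0 °C) into the Weinreb amide 2-hydroxy-N-methoxy-4-(methoxymethoxy)-N-methyl-3,5-bis(3-methylbut-2-en-1-yl)benzamide F5. Its chelated tetrahedral intermediate with excess MeMgBr (THF, 0 °C) collapses to 10 only on work-up.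

**Step 6.**
- What may go wrong: slow insertion, because the 7-alkoxy group makes the chromone a weak acceptor, so protodeboronation of 13 may outrun the addition. Face selectivity may be insufficient on this 8-substituted substrate. Palladium hydride or aryl-palladium may engage the prenyl alkenes.
- Fallback: it sets out from 10 and returns at 14. Claisen–Schmidt condensation of 10 with purchased 4-(methoxymethoxy)benzaldehyde F6 (KOH, EtOH) gives the chalcone (2E)-1-[2-hydroxy-4-(methoxymethoxy)-3,5-bis(3-methylbut-2-en-1-yl)phenyl]-3-[4-(methoxymethoxy)phenyl]prop-2-en-1-one F7. Closure with NaOAc in refluxing ethanol gives the racemic flavanone F8. Preparative chromatography on a polysaccharide-carbamate chiral phase gives 14. The unwanted (2R)-enantiomer F9 is returned to the F7/F8 equilibrium with base and recycled.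

**Step 7.**
- What may go wrong: erosion of enantiopurity through acid-promoted reversible opening of ring C, and acid-catalysed addition of the freed 7-OH across a neighbouring prenyl double bond.
- Fallback: it sets out from 12 and ends at 15. The acetal of 12 is removed with HCl in methanol at the achiral chromone stage, where there is no configuration to lose and a gentler Lewis-acid variant can be tried without risk. This gives 7-hydroxy-6,8-bis(3-methylbut-2-en-1-yl)-4H-chromen-4-one F10. Silylation (TBSCl, imidazole, DMF) gives 7-[(tert-butyldimethylsilyl)oxy]-6,8-bis(3-methylbut-2-en-1-yl)-4H-chromen-4-one F11. The conjugate addition of step 6 with purchased [4-(tert-butyldimethylsilyloxy)phenyl]boronic acid F12 gives the bis-silyl flavanone (2S)-7-[(tert-butyldimethylsilyl)oxy]-2-[4-(tert-butyldimethylsilyloxy)phenyl]-6,8-bis(3-methylbut-2-en-1-yl)-2,3-dihydro-4H-chromen-4-one F13. KHF2 in methanol at room temperature then frees both phenols under nearly neutral conditions to give 15.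

## Further compounds

F1 | step 2 | 1-(2,4-dihydroxyphenyl)ethan-1-one (purchased) | CC(=O)c1ccc(O)cc1O
F2 | step 2 | 1-[2,4-dihydroxy-3,5-bis(3-methylbut-2-en-1-yl)phenyl]ethan-1-one | CC(=O)c1cc(CC=C(C)C)c(O)c(CC=C(C)C)c1O
F3 | step 1 | 6-methylhept-5-en-2-one N,N-dimethylhydrazone | CC(C)=CCCC(C)=NN(C)C
F4 | step 1 | 2,10-dimethylundeca-2,9-dien-6-one N,N-dimethylhydrazone | CC(C)=CCCC(CCC=C(C)C)=NN(C)C
F5 | step 4 | 2-hydroxy-N-methoxy-4-(methoxymethoxy)-N-methyl-3,5-bis(3-methylbut-2-en-1-yl)benzamide | CON(C)C(=O)c1cc(CC=C(C)C)c(OCOC)c(CC=C(C)C)c1O
F6 | step 6 | 4-(methoxymethoxy)benzaldehyde (purchased) | COCOc1ccc(C=O)cc1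
F7 | step 6 | (2E)-1-[2-hydroxy-4-(methoxymethoxy)-3,5-bis(3-methylbut-2-en-1-yl)phenyl]-3-[4-(methoxymethoxy)phenyl]prop-2-en-1-one | COCOc1ccc(/C=C/C(=O)c2cc(CC=C(C)C)c(OCOC)c(CC=C(C)C)c2O)cc1
F8 | step 6 | racemic 7-(methoxymethoxy)-2-[4-(methoxymethoxy)phenyl]-6,8-bis(3-methylbut-2-en-1-yl)-2,3-dihydro-4H-chromen-4-one | CC(C)=CCc1cc2c(c(CC=C(C)C)c1OCOC)OC(c1ccc(OCOC)cc1)CC2=O
F9 | step 6 | (2R)-7-(methoxymethoxy)-2-[4-(methoxymethoxy)phenyl]-6,8-bis(3-methylbut-2-en-1-yl)-2,3-dihydro-4H-chromen-4-one | CC(C)=CCc1cc2c(c(CC=C(C)C)c1OCOC)O[C@@H](c1ccc(OCOC)cc1)CC2=O
F10 | step 7 | 7-hydroxy-6,8-bis(3-methylbut-2-en-1-yl)-4H-chromen-4-one | O=c1ccoc2c(CC=C(C)C)c(O)c(CC=C(C)C)cc12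
F11 | step 7 | 7-[(tert-butyldimethylsilyl)oxy]-6,8-bis(3-methylbut-2-en-1-yl)-4H-chromen-4-one | O=c1ccoc2c(CC=C(C)C)c(O[Si](C)(C)C(C)(C)C)c(CC=C(C)C)cc12
F12 | step 7 | [4-(tert-butyldimethylsilyloxy)phenyl]boronic acid (purchased) | CC(C)(C)[Si](C)(C)Oc1ccc(B(O)O)cc1
F13 | step 7 | (2S)-7-[(tert-butyldimethylsilyl)oxy]-2-[4-(tert-butyldimethylsilyloxy)phenyl]-6,8-bis(3-methylbut-2-en-1-yl)-2,3-dihydro-4H-chromen-4-one | CC(C)=CCc1cc2c(c(CC=C(C)C)c1O[Si](C)(C)C(C)(C)C)O[C@H](c1ccc(O[Si](C)(C)C(C)(C)C)cc1)CC2=O
A1 | alternative 1 | (2S)-2-[4-(tert-butyldimethylsilyloxy)phenyl]-7-hydroxy-6,8-bis(3-methylbut-2-en-1-yl)-2,3-dihydro-4H-chromen-4-one | CC(C)=CCc1cc2c(c(CC=C(C)C)c1O)O[C@H](c1ccc(O[Si](C)(C)C(C)(C)C)cc1)CC2=O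
A2 | alternative 1 | (2S)-2-[4-(tert-butyldimethylsilyloxy)phenyl]-7-hydroxy-6,8-di(prop-2-en-1-yl)-2,3-dihydro-4H-chromen-4-one | C=CCc1cc2c(c(CC=C)c1O)O[C@H](c1ccc(O[Si](C)(C)C(C)(C)C)cc1)CC2=O
A3 | alternative 1 | 2-methylbut-2-ene | CC=C(C)C
A4 | alternative 2 | (2S,4S)-7-(methoxymethoxy)-2-[4-(methoxymethoxy)phenyl]-6,8-bis(3-methylbut-2-en-1-yl)-3,4-dihydro-2H-chromen-4-ol | CC(C)=CCc1cc2c(c(CC=C(C)C)c1OCOC)O[C@H](c1ccc(OCOC)cc1)C[C@@H]2O
A5 | alternative 2 | (1S,3S)-1-[2-bromo-4-(methoxymethoxy)-3,5-bis(3-methylbut-2-en-1-yl)phenyl]-3-[4-(methoxymethoxy)phenyl]propane-1,3-diol | CC(C)=CCc1cc(c(Br)c(CC=C(C)C)c1OCOC)[C@@H](O)C[C@H](O)c1ccc(OCOC)cc1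
A6 | alternative 3 | 2,6-bis(3-methylbut-2-en-1-yl)-3-[(triisopropylsilyl)oxy]phenol | CC(C)=CCc1ccc(O[Si](C(C)C)(C(C)C)C(C)C)c(CC=C(C)C)c1O
A7 | alternative 3 | (3E)-1-diazo-7-methylocta-3,6-dien-2-one | CC(C)=CC/C=C/C(=O)C=[N+]=[N-]
A8 | alternative 3 | triisopropyl[(5-methylhex-4-en-1-yn-1-yl)oxy]silane | CC(C)=CCC#CO[Si](C(C)C)(C(C)C)C(C)C
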